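**Retrosynthetic overview**
1. Target ⇒ removal of two MOM ethers from a (2S)-flavanone. Ring C is closed just before by a catalyst-controlled oxa-Michael addition of the 2′-OH onto the chalcone enone (C2–O1 bond, the only stereocentre).
2. Chalcone ⇒ Claisen–Schmidt union (Cα=Cβ) of a ring A acetophenone and a ring B chromene aldehyde.
3. Ring B aldehyde ⇒ pyran ring closed by oxidative cyclisation of an ortho-prenylphenol (ortho-quinone methide, then oxa-6π) ⇒ C5-prenylation of 2,4-dihydroxybenzaldehyde.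
4. Ring A ketone ⇒ radical Markovnikov hydration of a prenyl group ⇒ regioselective bis-MOM protection ⇒ C-prenylation of 2,4,6-trihydroxyacetophenone.
5. Ring order: rings A and B are bought as aromatics; the pyran ring is formed first (on the ring B fragment), ring C last.

Assumption: the quinidine-derived thiourea of step 7 is taken as the pseudo-enantiomer that gives the 2S product. This is not established for this substrate; the sign is checked by circular dichroism on the first run, and the quinine-derived pseudo-enantiomer is used instead if it is reversed.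

**Step 1**
Reactants: 1 2,4-dihydroxybenzaldehyde; 2 2-methylbut-3-en-2-ol
Product: 3 2,4-dihydroxy-5-(3-methylbut-2-en-1-yl)benzaldehyde
Conditions: BF3·OEt2 (0.3 equiv), 1,4-dioxane, rt, 16 h
Reagents that add atoms: 2-methylbut-3-en-2-ol, CC(C)(O)C=C
Why: Friedel–Crafts (nuclear) prenylation, in which the dimethylallyl cation attacks C5 (para to the 2-OH, ortho to the 4-OH, the less hindered activated site); the minor C3 isomer is removed by chromatography and no stereocentre is formed.

**Step 2**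
Reactants: 3 2,4-dihydroxy-5-(3-methylbut-2-en-1-yl)benzaldehyde
Product: 5 7-hydroxy-2,2-dimethyl-2H-chromene-6-carbaldehyde, via ortho-quinone methide 4 (not isolated)
Conditions: DDQ (1.1 equiv), toluene, 80 °C, 1 h
Reagents that add atoms: none
Why: DDQ dehydrogenation of the ortho-prenylphenol gives the ortho-quinone methide, which closes by oxa-6π electrocyclisation as in the presumed biosynthetic oxidative cyclisation; only the 4-OH is ortho to the prenyl group, so only the linear chromene can form.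

**Step 3**
Reactants: 6 1-(2,4,6-trihydroxyphenyl)ethan-1-one; 7 1-bromo-3-methylbut-2-ene
Product: 8 1-[2,4,6-trihydroxy-3-(3-methylbut-2-en-1-yl)phenyl]ethan-1-one
Conditions: prenyl bromide (1.0 equiv), DBU (1.0 equiv), THF, 0 °C → rt, 24 h
Reagents that add atoms: 1-bromo-3-methylbut-2-ene, CC(C)=CCBr
Why: C-alkylation of the acylphloroglucinol anion (a vinylogous acid) with an allylic bromide; the two free ring carbons are equivalent, so a single mono-C-prenyl isomer results.

**Step 4**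
Reactants: 8 1-[2,4,6-trihydroxy-3-(3-methylbut-2-en-1-yl)phenyl]ethan-1-one; 9 chloromethyl methyl ether
Product: 10 1-[2-hydroxy-4,6-bis(methoxymethoxy)-3-(3-methylbut-2-en-1-yl)phenyl]ethan-1-one
Conditions: MOMCl (2.2 equiv), K2CO3 (3 equiv), acetone, 0 °C → rt, 4 h
Reagents that add atoms: chloromethyl methyl ether, COCCl
Why: Williamson-type acetal protection takes the 4-OH and the unhindered 6-OH, while the 2-OH, flanked by the prenyl group and held in the hydrogen-bonded chelate with the ketone, stays free; this fixes which oxygen later closes ring C.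

**Step 5**
Reactants: 10 1-[2-hydroxy-4,6-bis(methoxymethoxy)-3-(3-methylbut-2-en-1-yl)phenyl]ethan-1-one; 11 dioxygen
Product: 12 1-[2-hydroxy-3-(3-hydroxy-3-methylbutyl)-4,6-bis(methoxymethoxy)phenyl]ethan-1-one
Conditions: Co(acac)2 (20 mol %), PhSiH3 (2.5 equiv), O2 (1 atm), THF, rt, 6 h; aqueous work-up
Reagents that add atoms: dioxygen, O=O
Why: Mukaiyama hydration (hydrogen-atom transfer to the trisubstituted alkene, O2 capture of the tertiary radical, reduction by silane) gives the Markovnikov tertiary alcohol without the chroman that a cationic hydration would form with the neighbouring phenol; it is run here because the chromene alkene is not yet in the molecule.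

**Step 6**
Reactants: 12 1-[2-hydroxy-3-(3-hydroxy-3-methylbutyl)-4,6-bis(methoxymethoxy)phenyl]ethan-1-one; 5 7-hydroxy-2,2-dimethyl-2H-chromene-6-carbaldehyde
Product: 14 (2E)-1-[2-hydroxy-3-(3-hydroxy-3-methylbutyl)-4,6-bis(methoxymethoxy)phenyl]-3-(7-hydroxy-2,2-dimethyl-2H-chromen-6-yl)prop-2-en-1-one, via aldol adduct 13 (not isolated)
Conditions: KOH (12 equiv, 50 % aq.), EtOH, 0 °C → rt, 72 h, dark; then AcOH to pH 6
Reagents that add atoms: none
Why: Claisen–Schmidt aldol condensation with E1cB dehydration to the E-enone; salicylaldehyde-type aldehydes condense as their phenoxides under excess KOH, and in strong base the product stays open-chain as its phenoxide.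

**Step 7**
Reactants: 14 (2E)-1-[2-hydroxy-3-(3-hydroxy-3-methylbutyl)-4,6-bis(methoxymethoxy)phenyl]-3-(7-hydroxy-2,2-dimethyl-2H-chromen-6-yl)prop-2-en-1-one
Product: 15 (2S)-8-(3-hydroxy-3-methylbutyl)-2-(7-hydroxy-2,2-dimethyl-2H-chromen-6-yl)-5,7-bis(methoxymethoxy)-2,3-dihydro-4H-chromen-4-one
Conditions: N-[3,5-bis(trifluoromethyl)phenyl]-N′-[(9R)-6′-methoxycinchonan-9-yl]thiourea (20 mol %), toluene, 4 Å molecular sieves, 0 °C → rt, 48–72 h
Reagents that add atoms: none
Why: Proposed new method: catalyst-controlled intramolecular oxa-Michael addition (the laboratory counterpart of the enzymatic chalcone-to-flavanone step) on an unactivated chalcone that keeps a free ring B phenol and a free tertiary alcohol; the quinuclidine nitrogen acts as general base on the chelated 2′-OH (the only free ortho oxygen of ring A, hence the 8-substituted product) while the thiourea N–H pair binds the carbonyl oxygen, the 6′-OMOM group twists the aryl ketone and favours ring closure, and the phenol adds to one enone face inside this hydrogen-bonded complex to set C2 as S under kinetic control in a non-polar solvent; the closest known reaction type is the cinchona-thiourea-catalysed asymmetric oxa-Michael cyclisation of 2′-hydroxychalcones and their β-ketoester-activated analogues.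

**Step 8**
Reactants: 15 (2S)-8-(3-hydroxy-3-methylbutyl)-2-(7-hydroxy-2,2-dimethyl-2H-chromen-6-yl)-5,7-bis(methoxymethoxy)-2,3-dihydro-4H-chromen-4-one
Product: 17 (2S)-5,7-dihydroxy-8-(3-hydroxy-3-methylbutyl)-2-(7-hydroxy-2,2-dimethyl-2H-chromen-6-yl)-2,3-dihydro-4H-chromen-4-one, via 7-O-MOM flavanone 16 (not isolated)
Conditions: NaHSO4·SiO2, CH2Cl2, rt, 2–4 h
Reagents that add atoms: none
Why: Acetal hydrolysis of phenolic MOM ethers on a mild heterogeneous acid (the chelated 5-OMOM goes first); in CH2Cl2 at rt the tertiary alcohol, the chromene and the acid-sensitive benzylic C2–O1 bond are not ionised, so the 2S centre is kept.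

**Compound list**
1 | 2,4-dihydroxybenzaldehyde | O=Cc1ccc(O)cc1O | starting material
2 | 2-methylbut-3-en-2-ol | CC(C)(O)C=C | starting material
3 | 2,4-dihydroxy-5-(3-methylbut-2-en-1-yl)benzaldehyde | O=Cc1cc(CC=C(C)C)c(O)cc1O | intermediate
4 | 6-hydroxy-3-(3-methylbut-2-en-1-ylidene)-4-oxocyclohexa-1,5-diene-1-carbaldehyde (ortho-quinone methide) | O=CC1=CC(=CC=C(C)C)C(=O)C=C1O | intermediate (not isolated)
5 | 7-hydroxy-2,2-dimethyl-2H-chromene-6-carbaldehyde | O=Cc1cc2C=CC(C)(C)Oc2cc1O | intermediate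
6 | 1-(2,4,6-trihydroxyphenyl)ethan-1-one | CC(=O)c1c(O)cc(O)cc1O | starting material
7 | 1-bromo-3-methylbut-2-ene | CC(C)=CCBr | starting material
8 | 1-[2,4,6-trihydroxy-3-(3-methylbut-2-en-1-yl)phenyl]ethan-1-one | CC(=O)c1c(O)cc(O)c(CC=C(C)C)c1O | intermediate
9 | chloromethyl methyl ether | COCCl | starting material
10 | 1-[2-hydroxy-4,6-bis(methoxymethoxy)-3-(3-methylbut-2-en-1-yl)phenyl]ethan-1-one | CC(=O)c1c(OCOC)cc(OCOC)c(CC=C(C)C)c1O | intermediate
11 | dioxygen | O=O | starting material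
12 | 1-[2-hydroxy-3-(3-hydroxy-3-methylbutyl)-4,6-bis(methoxymethoxy)phenyl]ethan-1-one | CC(=O)c1c(OCOC)cc(OCOC)c(CCC(C)(C)O)c1O | intermediate
13 | (3RS)-3-hydroxy-1-[2-hydroxy-3-(3-hydroxy-3-methylbutyl)-4,6-bis(methoxymethoxy)phenyl]-3-(7-hydroxy-2,2-dimethyl-2H-chromen-6-yl)propan-1-one (aldol adduct) | O=C(CC(O)c1cc2C=CC(C)(C)Oc2cc1O)c1c(OCOC)cc(OCOC)c(CCC(C)(C)O)c1O | intermediate (not isolated)
14 | (2E)-1-[2-hydroxy-3-(3-hydroxy-3-methylbutyl)-4,6-bis(methoxymethoxy)phenyl]-3-(7-hydroxy-2,2-dimethyl-2H-chromen-6-yl)prop-2-en-1-one | O=C(/C=C/c1cc2C=CC(C)(C)Oc2cc1O)c1c(OCOC)cc(OCOC)c(CCC(C)(C)O)c1O | intermediate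
15 | (2S)-8-(3-hydroxy-3-methylbutyl)-2-(7-hydroxy-2,2-dimethyl-2H-chromen-6-yl)-5,7-bis(methoxymethoxy)-2,3-dihydro-4H-chromen-4-one | CC(C)(O)CCc1c(OCOC)cc(OCOC)c2c1O[C@H](c1cc3c(cc1O)OC(C)(C)C=C3)CC2=O | intermediate
16 | (2S)-5-hydroxy-8-(3-hydroxy-3-methylbutyl)-2-(7-hydroxy-2,2-dimethyl-2H-chromen-6-yl)-7-(methoxymethoxy)-2,3-dihydro-4H-chromen-4-one | CC(C)(O)CCc1c(OCOC)cc(O)c2c1O[C@H](c1cc3c(cc1O)OC(C)(C)C=C3)CC2=O | intermediate (not isolated)
17 | (2S)-5,7-dihydroxy-8-(3-hydroxy-3-methylbutyl)-2-(7-hydroxy-2,2-dimethyl-2H-chromen-6-yl)-2,3-dihydro-4H-chromen-4-one | CC(C)(O)CCc1c(O)cc(O)c2c1O[C@H](c1cc3c(cc1O)OC(C)(C)C=C3)CC2=O | target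

**Totals and risks**
Total step count: 8. Longest linear sequence: 6 steps (6 → 8 → 10 → 12 → 14 → 15 → 17, steps 3 to 8).

Step 7 is the most likely to fail. The closure is reversible, the ring B phenol can tie up the catalyst, and enantioselectivity on unactivated chalcones is usually only moderate. The fallback gives up catalyst control and resolves instead. It sets out from 14, which is cyclised with NaOAc in EtOH at reflux to racemic (2RS)-8-(3-hydroxy-3-methylbutyl)-2-(7-hydroxy-2,2-dimethyl-2H-chromen-6-yl)-5,7-bis(methoxymethoxy)-2,3-dihydro-4H-chromen-4-one F1. Preparative chiral supercritical-fluid chromatography (amylose tris(3,5-dimethylphenylcarbamate) phase, CO2/MeOH) then delivers 15, where the route is rejoined. The unwanted (2R)-8-(3-hydroxy-3-methylbutyl)-2-(7-hydroxy-2,2-dimethyl-2H-chromen-6-yl)-5,7-bis(methoxymethoxy)-2,3-dihydro-4H-chromen-4-one F2 is reopened with KOH in EtOH to 14 and recycled.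

Step 6 is the second risk. The aldehyde reacts as an ortho-phenoxide with a para oxygen donor and is a poor electrophile, and the ketone is hindered. The fallback masks that phenol at the cost of one extra step. It sets out from 5, which with MOMCl and K2CO3 in acetone gives 7-(methoxymethoxy)-2,2-dimethyl-2H-chromene-6-carbaldehyde F3. Condensation of this with 12 (KOH, EtOH, rt) gives (2E)-1-[2-hydroxy-3-(3-hydroxy-3-methylbutyl)-4,6-bis(methoxymethoxy)phenyl]-3-[7-(methoxymethoxy)-2,2-dimethyl-2H-chromen-6-yl]prop-2-en-1-one F4. Ring closure with the thiourea of step 7 gives (2S)-8-(3-hydroxy-3-methylbutyl)-5,7-bis(methoxymethoxy)-2-[7-(methoxymethoxy)-2,2-dimethyl-2H-chromen-6-yl]-2,3-dihydro-4H-chromen-4-one F5, and NaHSO4·SiO2 in CH2Cl2 removes all three MOM groups. The fallback comes back to the route at 17.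

Step 8 is the third risk. The C2–O1 bond is a 2,4-dioxygenated benzylic aryl ether, so acid can ionise it and erode the ee, and the tertiary alcohol can close onto the 7-OH to a chroman. The fallback changes the protecting group to one removed without acid. It sets out from 8, which is hydrated first (Co(acac)2, PhSiH3, O2, THF) to 1-[2,4,6-trihydroxy-3-(3-hydroxy-3-methylbutyl)phenyl]ethan-1-one F6. Allyl bromide and K2CO3 in acetone give 1-[2-hydroxy-3-(3-hydroxy-3-methylbutyl)-4,6-bis(prop-2-en-1-yloxy)phenyl]ethan-1-one F7. Condensation with 5 (KOH, EtOH) gives (2E)-1-[2-hydroxy-3-(3-hydroxy-3-methylbutyl)-4,6-bis(prop-2-en-1-yloxy)phenyl]-3-(7-hydroxy-2,2-dimethyl-2H-chromen-6-yl)prop-2-en-1-one F8. Ring closure as in step 7 gives (2S)-8-(3-hydroxy-3-methylbutyl)-2-(7-hydroxy-2,2-dimethyl-2H-chromen-6-yl)-5,7-bis(prop-2-en-1-yloxy)-2,3-dihydro-4H-chromen-4-one F9. Pd(PPh3)4 with morpholine in THF at rt then removes both allyl groups under neutral conditions, and the fallback comes back to the route at 17.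

**Further compounds**
F1 | step 7 | (2RS)-8-(3-hydroxy-3-methylbutyl)-2-(7-hydroxy-2,2-dimethyl-2H-chromen-6-yl)-5,7-bis(methoxymethoxy)-2,3-dihydro-4H-chromen-4-one | CC(C)(O)CCc1c(OCOC)cc(OCOC)c2c1OC(c1cc3c(cc1O)OC(C)(C)C=C3)CC2=O
F2 | step 7 | (2R)-8-(3-hydroxy-3-methylbutyl)-2-(7-hydroxy-2,2-dimethyl-2H-chromen-6-yl)-5,7-bis(methoxymethoxy)-2,3-dihydro-4H-chromen-4-one | CC(C)(O)CCc1c(OCOC)cc(OCOC)c2c1O[C@@H](c1cc3c(cc1O)OC(C)(C)C=C3)CC2=O
F3 | step 6 | 7-(methoxymethoxy)-2,2-dimethyl-2H-chromene-6-carbaldehyde | O=Cc1cc2C=CC(C)(C)Oc2cc1OCOC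
F4 | step 6 | (2E)-1-[2-hydroxy-3-(3-hydroxy-3-methylbutyl)-4,6-bis(methoxymethoxy)phenyl]-3-[7-(methoxymethoxy)-2,2-dimethyl-2H-chromen-6-yl]prop-2-en-1-one | O=C(/C=C/c1cc2C=CC(C)(C)Oc2cc1OCOC)c1c(OCOC)cc(OCOC)c(CCC(C)(C)O)c1O
F5 | step 6 | (2S)-8-(3-hydroxy-3-methylbutyl)-5,7-bis(methoxymethoxy)-2-[7-(methoxymethoxy)-2,2-dimethyl-2H-chromen-6-yl]-2,3-dihydro-4H-chromen-4-one | CC(C)(O)CCc1c(OCOC)cc(OCOC)c2c1O[C@H](c1cc3c(cc1OCOC)OC(C)(C)C=C3)CC2=O
F6 | step 8 | 1-[2,4,6-trihydroxy-3-(3-hydroxy-3-methylbutyl)phenyl]ethan-1-one | CC(=O)c1c(O)cc(O)c(CCC(C)(C)O)c1O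
F7 | step 8 | 1-[2-hydroxy-3-(3-hydroxy-3-methylbutyl)-4,6-bis(prop-2-en-1-yloxy)phenyl]ethan-1-one | CC(=O)c1c(OCC=C)cc(OCC=C)c(CCC(C)(C)O)c1O
F8 | step 8 | (2E)-1-[2-hydroxy-3-(3-hydroxy-3-methylbutyl)-4,6-bis(prop-2-en-1-yloxy)phenyl]-3-(7-hydroxy-2,2-dimethyl-2H-chromen-6-yl)prop-2-en-1-one | O=C(/C=C/c1cc2C=CC(C)(C)Oc2cc1O)c1c(OCC=C)cc(OCC=C)c(CCC(C)(C)O)c1O
F9 | step 8 | (2S)-8-(3-hydroxy-3-methylbutyl)-2-(7-hydroxy-2,2-dimethyl-2H-chromen-6-yl)-5,7-bis(prop-2-en-1-yloxy)-2,3-dihydro-4H-chromen-4-one | CC(C)(O)CCc1c(OCC=C)cc(OCC=C)c2c1O[C@H](c1cc3c(cc1O)OC(C)(C)C=C3)CC2=O
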